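**Plan**

- Retrosynthesis: the methoxy-quinone ring (ring A) is cut at its C(=O)–C(OMe) bond (6π closure) and its C(=O)–C(CH3) bond (vinyl addition). Further cuts: squarate C–CH2, ring-B aryl–CH2 and aryl–CH3.
- Enabling feature: ring A is a hexasubstituted p-quinone. Its C(=O)–C(chain)=C(OH)–C(=O) half is the four carbons of a squarate; its C(CH3)=C(OCH3) half is a 1-methoxypropen-2-yl unit.
- Forward: ring B is bought as 2,5-dihydroxybenzoquinone and masked as a tetrakis(MOM) arene. Two directed lithiations add CH3 and the C14 chain, and the chain Grignard goes onto di-tert-butyl squarate.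
- A β-methoxyvinyllithium is added, and thermal 4π opening/6π closure then builds ring A, the only ring closed in the route, last.
- The OMe/OH distinction of ring A is carried as methyl ether versus tert-butyl ether. One acid treatment removes the tert-butyl and four MOM groups, and air oxidises the ring-B tetrol to the dihydroxyquinone.
- Stereochemistry: the target has no stereocentre and no stereogenic double bond; only positional control is needed and connectivity supplies it.

Key step: step 7

Remark: the target is achiral, so no enantiomer question arises; it is treated as the hydroxyquinone tautomer drawn. 1,14-Dibromotetradecane, di-tert-butyl squarate and 2-bromo-1,1-dimethoxypropane are assumed to be purchasable. Ar = 4-methyl-2,3,5,6-tetrakis(methoxymethoxy)phenyl.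

**Route**

Step 1
Reactants: 1 2,5-dihydroxy-1,4-benzoquinone
Product: 3 1,2,4,5-tetrakis(methoxymethoxy)benzene, via benzene-1,2,4,5-tetrol 2 (not isolated)
Conditions: H2 (1 atm), Pd/C, THF, rt; filter under Ar; NaH, MOMCl, DMF, 0 °C to rt
Reagents that add atoms: chloromethyl methyl ether, COCCl
Why: Catalytic hydrogenation should reduce the quinone to the air-sensitive tetrol, which is O-alkylated fourfold without isolation (Williamson-type MOM protection) to give an arene suited to directed ortho-metalation.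

Step 2
Reactants: 3 1,2,4,5-tetrakis(methoxymethoxy)benzene
Product: 5 3-methyl-1,2,4,5-tetrakis(methoxymethoxy)benzene, via aryllithium 4 (not isolated)
Conditions: n-BuLi (1.05 equiv), THF, −20 to 0 °C; MeI, −78 °C to rt
Reagents that add atoms: iodomethane, CI
Why: Directed ortho-metalation at a C–H flanked by two OMOM groups, followed by SN2 methylation of the aryllithium, should give the monomethyl arene.

Step 3
Reactants: 5 3-methyl-1,2,4,5-tetrakis(methoxymethoxy)benzene; 6 1,14-dibromotetradecane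
Product: 8 1-(14-bromotetradecyl)-4-methyl-2,3,5,6-tetrakis(methoxymethoxy)benzene, via aryllithium 7 (not isolated)
Conditions: n-BuLi, THF, 0 °C; cannulate into 6 (4 equiv), THF/DMPU, −78 °C to rt
Reagents that add atoms: none
Why: A second directed ortho-metalation at the only remaining ring C–H (doubly OMOM-flanked, so ring lithiation should outrun lateral lithiation of the methyl) and SN2 alkylation, with inverse addition to excess dibromide to limit double alkylation.

Step 4
Reactants: 8 1-(14-bromotetradecyl)-4-methyl-2,3,5,6-tetrakis(methoxymethoxy)benzene; 9 di-tert-butyl squarate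
Product: 12 3-tert-butoxy-4-[14-(Ar)tetradecyl]cyclobut-3-ene-1,2-dione, via Grignard reagent 10 (not isolated), via magnesium alkoxide 11 (not isolated)
Conditions: Mg, I2 (cat.), THF, 40 °C; add to 9, THF, −78 °C; TFAA, −78 °C; aq. NaHCO3
Reagents that add atoms: none
Why: Grignard 1,2-addition to one squarate carbonyl, then TFAA-induced ionisation with 1,3-oxygen transposition and loss of one tert-butyl group, should give the 3-alkoxy-4-alkylcyclobutenedione, whose remaining vinylogous tert-butyl ester is the latent ring-A hydroxyl.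

Step 5
Reactants: 13 2-bromo-1,1-dimethoxypropane (racemic)
Product: 14 (Z)-2-bromo-1-methoxyprop-1-ene
Conditions: TMSOTf, i-Pr2NEt, CH2Cl2, −20 °C to rt; fractional distillation
Reagents that add atoms: none
Why: Silyl triflate/amine-mediated elimination of methanol from an acetal through its oxocarbenium ion (acetal-to-enol-ether conversion) should give the β-bromo enol ether; the Z isomer (Br cis to OMe) is carried on because its lithio derivative is chelation-stabilised.

Step 6
Reactants: 14 (Z)-2-bromo-1-methoxyprop-1-ene; 12 3-tert-butoxy-4-[14-(Ar)tetradecyl]cyclobut-3-ene-1,2-dione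
Product: 16 3-tert-butoxy-4-hydroxy-4-[(Z)-1-methoxyprop-1-en-2-yl]-2-[14-(Ar)tetradecyl]cyclobut-2-en-1-one (racemic), via vinyllithium 15 (not isolated)
Conditions: 14, t-BuLi (2 equiv), Et2O, −78 °C; add to 12, THF, −78 °C; cold H2O quench; used crude, acid-free
Reagents that add atoms: none
Why: Bromine–lithium exchange with retention gives a cis-β-methoxyvinyllithium that should add 1,2 to the more electrophilic ketone carbonyl next to the tert-butoxy-bearing carbon (the other carbonyl is a vinylogous ester), the regiochemistry established for 3-alkoxy-4-alkylcyclobutenediones; the new carbinol centre is racemic and disappears in step 7.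

Step 7
Reactants: 16 3-tert-butoxy-4-hydroxy-4-[(Z)-1-methoxyprop-1-en-2-yl]-2-[14-(Ar)tetradecyl]cyclobut-2-en-1-one
Product: 19 3-tert-butoxy-6-methoxy-5-methyl-2-[14-(Ar)tetradecyl]cyclohexa-2,5-diene-1,4-dione, via dienylketene 17 (not isolated), via hydroquinone 18 (not isolated)
Conditions: degassed toluene, 110 °C; cool; Ag2O, Et2O, rt
Reagents that add atoms: none
Why: Heating should open the cyclobutenone C1–C4 bond by conrotatory 4π electrocyclic ring opening to dienylketene 17, the C4 hydroxyl rotating outward (donor torquoselectivity) so that the methoxypropenyl group sits inward, cis to the ketene. Ring A is then closed by thermal disrotatory 6π electrocyclisation joining the ketene carbon to the methoxy-bearing vinyl terminus, and the cyclohexadienone enolises to hydroquinone 18, which Ag2O dehydrogenates to quinone 19. The closest known reaction type is the Liebeskind–Moore ring expansion of 4-alkenyl-4-hydroxycyclobutenones to hydroquinones and quinones. No stereocentre is created, since the sp3 carbons of 16 and of the cyclohexadienone both become sp2. The selectivity needed is positional and is fixed by connectivity: the squarate carbons deliver C(=O)–C(chain)=C(OtBu)–C(=O) and the vinyl unit delivers C(CH3)=C(OCH3), so OMe must end beside the carbonyl flanked by the chain and CH3 beside the carbonyl flanked by OtBu. Chemoselectivity rests on neutral conditions, which spare the enol ether, MOM and tert-butyl groups, and on Ag2O oxidising only the free hydroquinone, not the fully etherified ring-B arene.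

Step 8
Reactants: 19 3-tert-butoxy-6-methoxy-5-methyl-2-[14-(Ar)tetradecyl]cyclohexa-2,5-diene-1,4-dione
Product: 21 2-hydroxy-3-[14-(2,5-dihydroxy-4-methyl-3,6-dioxocyclohexa-1,4-dien-1-yl)tetradecyl]-5-methoxy-6-methylcyclohexa-2,5-diene-1,4-dione, via tetrol quinone 20 (not isolated)
Conditions: TFA/CH2Cl2/H2O, 0 °C to rt; then stir open to air
Reagents that add atoms: none
Why: Acid should cleave the four aryl MOM acetals and the vinylogous tert-butyl ester (loss of isobutene), and the liberated 1,2,4,5-tetrol autoxidises in air to the 2,5-dihydroxy-p-quinone, while the ring-A methoxy group, a vinylogous methyl ester, should tolerate cold dilute acid.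

**Compound list**

1 | 2,5-dihydroxy-1,4-benzoquinone | O=C1C=C(O)C(=O)C=C1O | starting material
2 | benzene-1,2,4,5-tetrol | Oc1cc(O)c(O)cc1O | intermediate
3 | 1,2,4,5-tetrakis(methoxymethoxy)benzene | COCOc1cc(OCOC)c(OCOC)cc1OCOC | intermediate
4 | [2,3,5,6-tetrakis(methoxymethoxy)phenyl]lithium | [Li]c1c(OCOC)c(OCOC)cc(OCOC)c1OCOC | intermediate
5 | 3-methyl-1,2,4,5-tetrakis(methoxymethoxy)benzene | Cc1c(OCOC)c(OCOC)cc(OCOC)c1OCOC | intermediate
6 | 1,14-dibromotetradecane | BrCCCCCCCCCCCCCCBr | starting material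
7 | [4-methyl-2,3,5,6-tetrakis(methoxymethoxy)phenyl]lithium | [Li]c1c(OCOC)c(OCOC)c(C)c(OCOC)c1OCOC | intermediate
8 | 1-(14-bromotetradecyl)-4-methyl-2,3,5,6-tetrakis(methoxymethoxy)benzene | BrCCCCCCCCCCCCCCc1c(OCOC)c(OCOC)c(C)c(OCOC)c1OCOC | intermediate
9 | di-tert-butyl squarate (3,4-di-tert-butoxycyclobut-3-ene-1,2-dione) | CC(C)(C)OC1=C(OC(C)(C)C)C(=O)C1=O | starting material
10 | [14-(Ar)tetradecyl]magnesium bromide | Br[Mg]CCCCCCCCCCCCCCc1c(OCOC)c(OCOC)c(C)c(OCOC)c1OCOC | intermediate
11 | bromomagnesium alkoxide of 2,3-di-tert-butoxy-4-hydroxy-4-[14-(Ar)tetradecyl]cyclobut-2-en-1-one (racemic) | CC(C)(C)OC1=C(OC(C)(C)C)C(O[Mg]Br)(CCCCCCCCCCCCCCc2c(OCOC)c(OCOC)c(C)c(OCOC)c2OCOC)C1=O | intermediate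
12 | 3-tert-butoxy-4-[14-(Ar)tetradecyl]cyclobut-3-ene-1,2-dione | CC(C)(C)OC1=C(CCCCCCCCCCCCCCc2c(OCOC)c(OCOC)c(C)c(OCOC)c2OCOC)C(=O)C1=O | intermediate
13 | 2-bromo-1,1-dimethoxypropane (racemic) | COC(OC)C(C)Br | starting material
14 | (Z)-2-bromo-1-methoxyprop-1-ene | CO/C=C(/C)Br | intermediate
15 | (E)-(1-methoxyprop-1-en-2-yl)lithium (Li cis to OMe) | CO/C=C(/C)[Li] | intermediate
16 | 3-tert-butoxy-4-hydroxy-4-[(Z)-1-methoxyprop-1-en-2-yl]-2-[14-(Ar)tetradecyl]cyclobut-2-en-1-one (racemic) | CO/C=C(/C)C1(O)C(OC(C)(C)C)=C(CCCCCCCCCCCCCCc2c(OCOC)c(OCOC)c(C)c(OCOC)c2OCOC)C1=O | intermediate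
17 | dienylketene: 3-tert-butoxy-4-hydroxy-6-methoxy-5-methyl-2-[14-(Ar)tetradecyl]hexa-1,3,5-trien-1-one, propenyl group cis to the ketene | CO/C=C(/C)\C(O)=C(\OC(C)(C)C)C(CCCCCCCCCCCCCCc1c(OCOC)c(OCOC)c(C)c(OCOC)c1OCOC)=C=O | intermediate
18 | 3-tert-butoxy-6-methoxy-5-methyl-2-[14-(Ar)tetradecyl]benzene-1,4-diol | COc1c(C)c(O)c(OC(C)(C)C)c(CCCCCCCCCCCCCCc2c(OCOC)c(OCOC)c(C)c(OCOC)c2OCOC)c1O | intermediate
19 | 3-tert-butoxy-6-methoxy-5-methyl-2-[14-(Ar)tetradecyl]cyclohexa-2,5-diene-1,4-dione | COC1=C(C)C(=O)C(OC(C)(C)C)=C(CCCCCCCCCCCCCCc2c(OCOC)c(OCOC)c(C)c(OCOC)c2OCOC)C1=O | intermediate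
20 | 2-hydroxy-5-methoxy-6-methyl-3-[14-(2,3,5,6-tetrahydroxy-4-methylphenyl)tetradecyl]cyclohexa-2,5-diene-1,4-dione | COC1=C(C)C(=O)C(O)=C(CCCCCCCCCCCCCCc2c(O)c(O)c(C)c(O)c2O)C1=O | intermediate
21 | 2-hydroxy-3-[14-(2,5-dihydroxy-4-methyl-3,6-dioxocyclohexa-1,4-dien-1-yl)tetradecyl]-5-methoxy-6-methylcyclohexa-2,5-diene-1,4-dione (CNP0130251.0) | COC1=C(C)C(=O)C(O)=C(CCCCCCCCCCCCCCC2=C(O)C(=O)C(C)=C(O)C2=O)C1=O | target

**Step count and risks**

Total steps: 8. Longest linear sequence: 7 (steps 1, 2, 3, 4, 6, 7, 8); step 5 is a one-step side branch.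

Steps most likely to fail:

Step 6. The vinyllithium may lose lithium methoxide by β-elimination, it may attack the vinylogous-ester carbonyl or displace tert-butoxide, and the enol-ether carbinol may undergo acid-triggered allylic transposition on work-up. The fallback sets out from 12 and returns at 19; it brings in the methyl-bearing carbon with a robust vinyllithium and installs the methoxy oxygen after ring formation. Isopropenyllithium (from 2-bromopropene and t-BuLi) is added to 12 to give 3-tert-butoxy-4-hydroxy-4-(prop-1-en-2-yl)-2-[14-(Ar)tetradecyl]cyclobut-2-en-1-one F1. Thermolysis and Ag2O oxidation as in step 7 should give 3-tert-butoxy-5-methyl-2-[14-(Ar)tetradecyl]-1,4-benzoquinone F2, which has one free ring C–H where the methoxy group belongs. Nucleophilic epoxidation (H2O2, Na2CO3) of the only double bond without an oxygen donor gives the 5,6-epoxide of F2, 3-tert-butoxy-1-methyl-4-[14-(Ar)tetradecyl]-7-oxabicyclo[4.1.0]hept-3-ene-2,5-dione F3. Base-mediated epoxide opening (DBU; the menadione oxide to phthiocol type of isomerisation) gives 3-tert-butoxy-6-hydroxy-5-methyl-2-[14-(Ar)tetradecyl]-1,4-benzoquinone F4. O-Methylation (MeI, Ag2O) then gives 19.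

Step 7. The inward methoxy group may slow the 6π closure so that the ketene is intercepted by the C4 hydroxyl (butenolide formation), or isobutene may be lost thermally to give an acidic hydroxycyclobutenone that hydrolyses the enol ether. The fallback sets out from 8 and returns at 20; it closes ring A by the Moore cyclisation of an enynylketene, which needs no alkene geometry, enol ether or tert-butyl group. Displacement with lithium acetylide–ethylenediamine (DMSO) gives 1-(hexadec-15-yn-1-yl)-4-methyl-2,3,5,6-tetrakis(methoxymethoxy)benzene F5. Lithiation and addition to dimethyl squarate give 4-hydroxy-2,3-dimethoxy-4-[16-(Ar)hexadec-1-yn-1-yl]cyclobut-2-en-1-one F6, which is silylated (TMSCl, Et3N) to its trimethylsilyl ether F7. MeLi addition to the remaining carbonyl, TFAA-induced 1,3-carbonyl transposition and desilylation (K2CO3, MeOH) give 4-hydroxy-2-methoxy-3-methyl-4-[16-(Ar)hexadec-1-yn-1-yl]cyclobut-2-en-1-one F8. Thermolysis (toluene, 110 °C; hydrogen transfer from OH to the ring radical) should give 2-methoxy-3-methyl-6-[14-(Ar)tetradecyl]-1,4-benzoquinone F9. Nucleophilic epoxidation (H2O2, Na2CO3) of the CH=C(chain) bond gives the epoxide of F9, 4-methoxy-3-methyl-1-[14-(Ar)tetradecyl]-7-oxabicyclo[4.1.0]hept-3-ene-2,5-dione F10. Base-mediated isomerisation gives 2-hydroxy-5-methoxy-6-methyl-3-[14-(Ar)tetradecyl]-1,4-benzoquinone F11, and the acid treatment of step 8 then leads to 20 and, in air, to 21.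

Step 8. The ring-A methoxy group may be hydrolysed or exchanged under acid, neighbouring phenols may be bridged as methylene acetals by the released formaldehyde equivalent, or MOM cleavage may stay incomplete. The fallback sets out from 19 and returns at 21; it unmasks ring B oxidatively instead of hydrolytically. CAN (MeCN/H2O, 0 °C) should oxidise the tetra-MOM arene of 19, with loss of two MOM groups, to 3-tert-butoxy-6-methoxy-5-methyl-2-{14-[2,5-bis(methoxymethoxy)-4-methyl-3,6-dioxocyclohexa-1,4-dien-1-yl]tetradecyl}-1,4-benzoquinone F12. Its remaining MOM groups (now vinylogous acetal esters) and the tert-butyl ether are far more labile than aryl MOM ethers and should come off with very mild acid (PPTS, aqueous acetone) to give 21.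

Further compounds
F1 | step 6 | 3-tert-butoxy-4-hydroxy-4-(prop-1-en-2-yl)-2-[14-(Ar)tetradecyl]cyclobut-2-en-1-one (racemic) | C=C(C)C1(O)C(OC(C)(C)C)=C(CCCCCCCCCCCCCCc2c(OCOC)c(OCOC)c(C)c(OCOC)c2OCOC)C1=O
F2 | step 6 | 3-tert-butoxy-5-methyl-2-[14-(Ar)tetradecyl]cyclohexa-2,5-diene-1,4-dione | CC1=CC(=O)C(CCCCCCCCCCCCCCc2c(OCOC)c(OCOC)c(C)c(OCOC)c2OCOC)=C(OC(C)(C)C)C1=O
F3 | step 6 | 3-tert-butoxy-1-methyl-4-[14-(Ar)tetradecyl]-7-oxabicyclo[4.1.0]hept-3-ene-2,5-dione (racemic cis epoxide) | CC12OC1C(=O)C(CCCCCCCCCCCCCCc3c(OCOC)c(OCOC)c(C)c(OCOC)c3OCOC)=C(OC(C)(C)C)C2=O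
F4 | step 6 | 3-tert-butoxy-6-hydroxy-5-methyl-2-[14-(Ar)tetradecyl]cyclohexa-2,5-diene-1,4-dione | CC1=C(O)C(=O)C(CCCCCCCCCCCCCCc2c(OCOC)c(OCOC)c(C)c(OCOC)c2OCOC)=C(OC(C)(C)C)C1=O
F5 | step 7 | 1-(hexadec-15-yn-1-yl)-4-methyl-2,3,5,6-tetrakis(methoxymethoxy)benzene | C#CCCCCCCCCCCCCCCc1c(OCOC)c(OCOC)c(C)c(OCOC)c1OCOC
F6 | step 7 | 4-hydroxy-2,3-dimethoxy-4-[16-(Ar)hexadec-1-yn-1-yl]cyclobut-2-en-1-one (racemic) | COC1=C(OC)C(O)(C#CCCCCCCCCCCCCCCc2c(OCOC)c(OCOC)c(C)c(OCOC)c2OCOC)C1=O
F7 | step 7 | 2,3-dimethoxy-4-(trimethylsilyloxy)-4-[16-(Ar)hexadec-1-yn-1-yl]cyclobut-2-en-1-one (racemic) | COC1=C(OC)C(O[Si](C)(C)C)(C#CCCCCCCCCCCCCCCc2c(OCOC)c(OCOC)c(C)c(OCOC)c2OCOC)C1=O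
F8 | step 7 | 4-hydroxy-2-methoxy-3-methyl-4-[16-(Ar)hexadec-1-yn-1-yl]cyclobut-2-en-1-one (racemic) | COC1=C(C)C(O)(C#CCCCCCCCCCCCCCCc2c(OCOC)c(OCOC)c(C)c(OCOC)c2OCOC)C1=O
F9 | step 7 | 2-methoxy-3-methyl-6-[14-(Ar)tetradecyl]cyclohexa-2,5-diene-1,4-dione | COC1=C(C)C(=O)C=C(CCCCCCCCCCCCCCc2c(OCOC)c(OCOC)c(C)c(OCOC)c2OCOC)C1=O
F10 | step 7 | 4-methoxy-3-methyl-1-[14-(Ar)tetradecyl]-7-oxabicyclo[4.1.0]hept-3-ene-2,5-dione (racemic cis epoxide) | COC1=C(C)C(=O)C2OC2(CCCCCCCCCCCCCCc3c(OCOC)c(OCOC)c(C)c(OCOC)c3OCOC)C1=O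
F11 | step 7 | 2-hydroxy-5-methoxy-6-methyl-3-[14-(Ar)tetradecyl]cyclohexa-2,5-diene-1,4-dione | COC1=C(C)C(=O)C(O)=C(CCCCCCCCCCCCCCc2c(OCOC)c(OCOC)c(C)c(OCOC)c2OCOC)C1=O
F12 | step 8 | 3-tert-butoxy-6-methoxy-5-methyl-2-{14-[2,5-bis(methoxymethoxy)-4-methyl-3,6-dioxocyclohexa-1,4-dien-1-yl]tetradecyl}cyclohexa-2,5-diene-1,4-dione | COC1=C(C)C(=O)C(OC(C)(C)C)=C(CCCCCCCCCCCCCCC2=C(OCOC)C(=O)C(C)=C(OCOC)C2=O)C1=O
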